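The lactone ring of the target is disconnected at C3, an isolated methylene flanked by the carbonyl C2 and the diarylmethine C4: excising this one carbon leaves a 3-arylbenzofuran-2-one. In the forward sense C3 is inserted as dibromocarbene into the enol-ether double bond of the derived 2-silyloxybenzofuran; cyclopropanation and ring opening create C2–C3 and C3–C4 and enlarge the furan ring to the pyranone ring in one operation. The precursor is a tris-O-silylated 4-bromo-3-(guaiacyl)benzofuran, made in two steps from 5-bromoresorcinol and a mandelic acid; its bromine later carries the styryl arm, and C4 is set by asymmetric conjugate reduction.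

Key step: step 3

Assumption: 2 is used as the commercial racemate, because its stereocenter becomes the enolisable C3 of benzofuranone 4 and is erased in step 2; the target is (R) at C4 (priorities C4a > aryl > C3 > H).
Conventions: TBS = tert-butyldimethylsilyl; coumarin numbering (O1, C2, C3, C4, C4a, C5–C8, C8a) is used for 8–13 and benzofuran numbering for 4, 5 and 7.

Step 1
Reactants: 1 5-bromoresorcinol; 2 4-hydroxy-3-methoxymandelic acid (racemic)
Product: 4 4-bromo-6-hydroxy-3-(4-hydroxy-3-methoxyphenyl)-1-benzofuran-2(3H)-one (racemic), via diarylacetic acid 3 (not isolated)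
Conditions: BF3·OEt2, 1,4-dioxane, rt to 60 °C (2 equiv of 1)
Reagents that add atoms: none
Why: Acid-promoted Friedel–Crafts hydroxyalkylation followed by lactonisation: the p-hydroxybenzylic cation from 2 should attack 1 at C4 (para to one hydroxyl, ortho to the other, the usual site of electrophilic substitution in 5-substituted resorcinols), the flanking hydroxyl of adduct 3 then closes the five-membered lactone, and the excess of 1 should suppress self-condensation of 2.

Step 2
Reactants: 4 4-bromo-6-hydroxy-3-(4-hydroxy-3-methoxyphenyl)-1-benzofuran-2(3H)-one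
Product: 5 4-bromo-2,6-bis(TBSO)-3-[4-(TBSO)-3-methoxyphenyl]-1-benzofuran
Conditions: TBSOTf (3.5 equiv), Et3N, CH2Cl2, 0 °C to rt; non-aqueous work-up, used directly
Reagents that add atoms: tert-butyldimethylsilyl trifluoromethanesulfonate, CC(C)(C)[Si](C)(C)OS(=O)(=O)C(F)(F)F
Why: Silyl triflate/amine soft enolisation: both phenols are silylated and the acidic, doubly benzylic C3–H lactone is trapped on oxygen, which is favoured because the O-silyl enol form is an aromatic benzofuran.

Step 3
Reactants: 5 4-bromo-2,6-bis(TBSO)-3-[4-(TBSO)-3-methoxyphenyl]-1-benzofuran; 6 bromoform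
Product: 8 3,5-dibromo-7-(TBSO)-4-[4-(TBSO)-3-methoxyphenyl]-2H-chromen-2-one, via dibromocyclopropane 7 (not isolated)
Conditions: KOtBu (2.5 equiv), pentane, −30 °C to rt (6 in excess)
Reagents that add atoms: none
Why: α-Elimination of bromoform with KOtBu generates electrophilic dibromocarbene, which should add in a concerted [2+1] manner across the C2=C3 bond of the furan ring to give the cis-fused dibromocyclopropane 7. Ionisation of the bromide syn to the benzofuran ring is coupled with disrotatory opening of the bond between the two former furan carbons and leads to an aromatic 2-silyloxybenzopyrylium ion, from which bromide removes the silyl group to unveil the 3-bromocoumarin 8. The closest known reaction type is the dihalocarbene one-carbon ring expansion of cyclic silyl enol ethers to 2-halo-enones, together with the Ciamician–Dennstedt-type expansion of indoles and benzofurans. The pyranone ring is not closed by cyclisation of a chain but by ring enlargement: the inserted carbon is first bonded to both furan carbons in a cheletropic three-membered ring closure, and the original five-ring bond is then cleaved electrocyclically. No stereocenter is created. The step needs chemoselectivity for the enol-ether bond over the two arenes and a single direction of opening; the first is secured by the ketene-acetal character of that bond (two oxygen donors), the second by the geometry of the bicycle (only loss of the endo bromide gives a cisoid allyl cation within a ring) and by oxygen stabilisation of the cation.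

Step 4
Reactants: 8 3,5-dibromo-7-(TBSO)-4-[4-(TBSO)-3-methoxyphenyl]-2H-chromen-2-one
Product: 9 5-bromo-7-(TBSO)-4-[4-(TBSO)-3-methoxyphenyl]-2H-chromen-2-one
Conditions: Zn dust, AcOH, THF, rt
Reagents that add atoms: none
Why: Dissolving-metal reductive dehalogenation: zinc should transfer electrons into the electron-poor α-bromo enoate so that the C3–Br bond is cleaved and the resulting zinc species is protonated by acetic acid, while the unactivated aryl C5–Br bond and the aryl silyl ethers should be inert under these conditions.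

Step 5
Reactants: 9 5-bromo-7-(TBSO)-4-[4-(TBSO)-3-methoxyphenyl]-2H-chromen-2-one
Product: 10 (4R)-5-bromo-7-(TBSO)-4-[4-(TBSO)-3-methoxyphenyl]-3,4-dihydro-2H-chromen-2-one
Conditions: Cu(OAc)2·H2O (cat.), (R)-DTBM-SEGPHOS (cat.), (EtO)2MeSiH (1.3 equiv), t-BuOH, toluene, 0 °C to rt
Reagents that add atoms: none
Why: Ligated copper hydride asymmetric 1,4-reduction of a 4-arylcoumarin: the chiral bisphosphine–CuH complex should deliver hydride to the Si face of C4 (priorities C4a > aryl > C3) to give the (R) centre under catalyst control, while tert-butanol protonates the copper enolate and turns the catalyst over; the (R)-ligand is chosen by analogy with 5-unsubstituted 4-arylcoumarins, the sense of induction is to be confirmed on the first run, and the (S)-ligand is the remedy if it is opposite.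

Step 6
Reactants: 10 (4R)-5-bromo-7-(TBSO)-4-[4-(TBSO)-3-methoxyphenyl]-3,4-dihydro-2H-chromen-2-one; 11 2-methoxy-4-vinylphenol
Product: 12 (4R)-7-(TBSO)-4-[4-(TBSO)-3-methoxyphenyl]-5-[(E)-2-(4-hydroxy-3-methoxyphenyl)ethenyl]-3,4-dihydro-2H-chromen-2-one
Conditions: Pd(P(t-Bu)3)2 (cat.), Cy2NMe, 1,4-dioxane, 80 °C (1.5 equiv of 11)
Reagents that add atoms: none
Why: Mizoroki–Heck reaction: oxidative addition of the hindered aryl bromide to the bulky, electron-rich zerovalent palladium–phosphine complex, syn-insertion of the styrene with aryl transfer to its terminal carbon and syn β-hydride elimination should give the (E)-stilbene, and C4 is not at risk because the weak amine base cannot ionise it and both para-oxygens are still silylated.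

Step 7
Reactants: 12 (4R)-7-(TBSO)-4-[4-(TBSO)-3-methoxyphenyl]-5-[(E)-2-(4-hydroxy-3-methoxyphenyl)ethenyl]-3,4-dihydro-2H-chromen-2-one
Product: 13 (4R)-7-hydroxy-4-(4-hydroxy-3-methoxyphenyl)-5-[(E)-2-(4-hydroxy-3-methoxyphenyl)ethenyl]-3,4-dihydro-2H-chromen-2-one
Conditions: TBAF, AcOH (1:1), THF, 0 °C to rt
Reagents that add atoms: none
Why: Fluoride-induced cleavage of both aryl silyl ethers; buffering with acetic acid keeps the liberated phenols protonated, so that neither opening of the aryl-ester lactone nor phenoxide-driven retro-Michael racemisation at C4 should occur.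

Compound list
1 | 5-bromoresorcinol | Oc1cc(O)cc(Br)c1 | starting material
2 | 4-hydroxy-3-methoxymandelic acid (racemic) | COc1cc(C(O)C(=O)O)ccc1O | starting material
3 | 2-(2-bromo-4,6-dihydroxyphenyl)-2-(4-hydroxy-3-methoxyphenyl)acetic acid (racemic, not isolated) | COc1cc(C(C(=O)O)c2c(O)cc(O)cc2Br)ccc1O | intermediate
4 | 4-bromo-6-hydroxy-3-(4-hydroxy-3-methoxyphenyl)-1-benzofuran-2(3H)-one (racemic) | COc1cc(C2C(=O)Oc3cc(O)cc(Br)c32)ccc1O | intermediate
5 | 4-bromo-2,6-bis(TBSO)-3-[4-(TBSO)-3-methoxyphenyl]-1-benzofuran | COc1cc(-c2c(O[Si](C)(C)C(C)(C)C)oc3cc(O[Si](C)(C)C(C)(C)C)cc(Br)c23)ccc1O[Si](C)(C)C(C)(C)C | intermediate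
6 | bromoform | BrC(Br)Br | starting material
7 | 1,1,6-tribromo-1a,4-bis(TBSO)-6b-[4-(TBSO)-3-methoxyphenyl]-1a,6b-dihydro-1H-cyclopropa[b][1]benzofuran (racemic, cis-fused, CBr2 bridging the former furan C2 and C3, not isolated) | COc1cc(C23c4c(Br)cc(O[Si](C)(C)C(C)(C)C)cc4OC2(O[Si](C)(C)C(C)(C)C)C3(Br)Br)ccc1O[Si](C)(C)C(C)(C)C | intermediate
8 | 3,5-dibromo-7-(TBSO)-4-[4-(TBSO)-3-methoxyphenyl]-2H-chromen-2-one | COc1cc(C2=C(Br)C(=O)Oc3cc(O[Si](C)(C)C(C)(C)C)cc(Br)c23)ccc1O[Si](C)(C)C(C)(C)C | intermediate
9 | 5-bromo-7-(TBSO)-4-[4-(TBSO)-3-methoxyphenyl]-2H-chromen-2-one | COc1cc(C2=CC(=O)Oc3cc(O[Si](C)(C)C(C)(C)C)cc(Br)c23)ccc1O[Si](C)(C)C(C)(C)C | intermediate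
10 | (4R)-5-bromo-7-(TBSO)-4-[4-(TBSO)-3-methoxyphenyl]-3,4-dihydro-2H-chromen-2-one | COc1cc([C@H]2CC(=O)Oc3cc(O[Si](C)(C)C(C)(C)C)cc(Br)c32)ccc1O[Si](C)(C)C(C)(C)C | intermediate
11 | 2-methoxy-4-vinylphenol | COc1cc(C=C)ccc1O | starting material
12 | (4R)-7-(TBSO)-4-[4-(TBSO)-3-methoxyphenyl]-5-[(E)-2-(4-hydroxy-3-methoxyphenyl)ethenyl]-3,4-dihydro-2H-chromen-2-one | COc1cc(/C=C/c2cc(O[Si](C)(C)C(C)(C)C)cc3c2[C@@H](c2ccc(O[Si](C)(C)C(C)(C)C)c(OC)c2)CC(=O)O3)ccc1O | intermediate
13 | (4R)-7-hydroxy-4-(4-hydroxy-3-methoxyphenyl)-5-[(E)-2-(4-hydroxy-3-methoxyphenyl)ethenyl]-3,4-dihydro-2H-chromen-2-one | COc1cc(/C=C/c2cc(O)cc3c2[C@@H](c2ccc(O)c(OC)c2)CC(=O)O3)ccc1O | target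

Total step count: 7. Longest linear sequence: 7 steps (from 1 or 2 to 13).

Steps most likely to fail

Step 3. The base may strip silyl groups before the carbene arrives, so that the lactone enolate is C-alkylated instead of cyclopropanated. The cyclopropane may also open incompletely, or alkoxide may attack the product lactone. The fallback replaces ring expansion by olefination and lactonisation of a 2-hydroxybenzophenone and sets out from 1. Friedel–Crafts acylation of 1 with vanillic acid in BF3·OEt2 at 90 °C should give (2-bromo-4,6-dihydroxyphenyl)(4-hydroxy-3-methoxyphenyl)methanone F1. TBSCl and imidazole (2.1 equiv, DMF, 0 °C) should then silylate the two unchelated phenols and leave the hydrogen-bonded ortho hydroxyl free, giving [2-bromo-6-hydroxy-4-(TBSO)phenyl][4-(TBSO)-3-methoxyphenyl]methanone F2. Heating F2 with Ph3P=C=C=O in toluene should add the free phenol to the ketene carbonyl and close the ring by intramolecular Wittig olefination of the diaryl ketone. This comes back to the route at 9, so that steps 1 to 4 are bypassed.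

Step 5. Hydride delivery to C4 may be slow because the C5 bromine sits peri to it, facial selectivity may be poor with the 4-aryl ring twisted out of plane, and the lactone carbonyl may be over-reduced to the lactol. The fallback exchanges asymmetric catalysis for outer-sphere reduction and resolution and sets out from 9. SmI2 in THF/MeOH, without HMPA so that the aryl bromide is kept, should give racemic 5-bromo-7-(TBSO)-4-[4-(TBSO)-3-methoxyphenyl]-3,4-dihydro-2H-chromen-2-one F3. Preparative chromatography on a chiral stationary phase would separate 10 from the unwanted (4S)-5-bromo-7-(TBSO)-4-[4-(TBSO)-3-methoxyphenyl]-3,4-dihydro-2H-chromen-2-one F4. The route is rejoined at 10.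

Step 1. The benzylic cation may attack the carbon between the two hydroxyls of 1, which after ring closure would give the 6-bromo-4-hydroxy lactone, and it may oligomerise with further 2. The fallback enforces the site of attack by steric shielding and sets out from 1. TBSCl and imidazole in DMF should give 1-bromo-3,5-bis(tert-butyldimethylsilyloxy)benzene F5, in which the carbon between the two silyloxy groups is blocked. Friedel–Crafts alkylation of F5 (in excess) with 2 under catalytic TfOH in (CF3)2CHOH at 0 °C should then take place only ortho to bromine and para to a silyloxy group, giving 2-[2-bromo-4,6-bis(tert-butyldimethylsilyloxy)phenyl]-2-(4-hydroxy-3-methoxyphenyl)acetic acid F6. TBAF in THF followed by acidification with aqueous HCl and gentle warming should release 3, which lactonises. The route is rejoined at 4.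

Further compounds
F1 | step 3 | (2-bromo-4,6-dihydroxyphenyl)(4-hydroxy-3-methoxyphenyl)methanone | COc1cc(C(=O)c2c(O)cc(O)cc2Br)ccc1O
F2 | step 3 | [2-bromo-6-hydroxy-4-(TBSO)phenyl][4-(TBSO)-3-methoxyphenyl]methanone | COc1cc(C(=O)c2c(O)cc(O[Si](C)(C)C(C)(C)C)cc2Br)ccc1O[Si](C)(C)C(C)(C)C
F3 | step 5 | racemic 5-bromo-7-(TBSO)-4-[4-(TBSO)-3-methoxyphenyl]-3,4-dihydro-2H-chromen-2-one | COc1cc(C2CC(=O)Oc3cc(O[Si](C)(C)C(C)(C)C)cc(Br)c32)ccc1O[Si](C)(C)C(C)(C)C
F4 | step 5 | (4S)-5-bromo-7-(TBSO)-4-[4-(TBSO)-3-methoxyphenyl]-3,4-dihydro-2H-chromen-2-one | COc1cc([C@@H]2CC(=O)Oc3cc(O[Si](C)(C)C(C)(C)C)cc(Br)c32)ccc1O[Si](C)(C)C(C)(C)C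
F5 | step 1 | 1-bromo-3,5-bis(tert-butyldimethylsilyloxy)benzene | CC(C)(C)[Si](C)(C)Oc1cc(Br)cc(O[Si](C)(C)C(C)(C)C)c1
F6 | step 1 | 2-[2-bromo-4,6-bis(tert-butyldimethylsilyloxy)phenyl]-2-(4-hydroxy-3-methoxyphenyl)acetic acid (racemic) | COc1cc(C(C(=O)O)c2c(O[Si](C)(C)C(C)(C)C)cc(O[Si](C)(C)C(C)(C)C)cc2Br)ccc1O
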